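The examiner puts the recipes on the table and asks for the share of J in J plus X.

| setting | winter | noon | dusk | maple | oak | elm | birch |
|---|---|---|---|---|---|---|---|
| Z | 0.050 M | 0.050 M | 0.050 M | 0.050 M | 0.050 M | 0.050 M (fed, over 50 s) | 0.050 M (fed, over 50 s) |
| E | 2.5 equiv | 2.5 equiv | 2.5 equiv | 2.50 equiv (fed, over 50 s) | 2.50 equiv | 2.50 equiv | 2.50 equiv |
| Q | 0.050 M | 0.025 M | 0.038 M | 0.0500 M | 0.0500 M | 0.0500 M | 0.0500 M |
| temperature | 10 °C | 25 °C | 10 °C | 25 °C | 25 °C | 25 °C |  |
| remark | run made earlier | run made earlier | run made earlier | all else is in the flask from the start; the feed brings no volume worth counting | everything together at the start | all else is in the flask from the start; the feed brings no volume worth counting | the addition at −15 °C, then warmed to 25 °C; the feed brings no volume worth counting |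
| time |  |  |  | 2.0 min | 2.0 min | 2.0 min | 2.0 min |

1. which flask leads in share of J in J plus X ("all alike" within 1.5 percentage points) (maple / oak / elm / birch / all alike)
2. share of J in J plus X at the end, maple
3. share of J in J plus X at the end, oak
4. share of J in J plus X at the end, elm
5. share of J in J plus X at the end, birch

winter run (percent of the Z charged)

| time / min | J / % | X / % |
|---|---|---|
| 0.500 | 2.1 | 0.6 |
| 1.00 | 6.9 | 0.6 |
| 2.00 | 10.2 | 4.7 |
| 3.00 | 11.3 | 1.2 |
| 4.00 | 14.1 | 1.1 |

noon run (percent of the Z charged)

| time / s | J / % | X / % |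
|---|---|---|
| 10.0 | 3.1 | 1.1 |
| 15.0 | 4.4 | 2.3 |
| 20.0 | 7.9 | 1.9 |
| 30.0 | 8.8 | 2.1 |
| 50.0 | 10.9 | 2.2 |
| 80.0 | 16.7 | 4.4 |
| 120 | 20.2 | 3.2 |

dusk run (percent of the Z charged)

| time / min | J / % | X / % |
|---|---|---|
| 0.500 | 2.8 | 0 |
| 1.00 | 6.6 | 0.2 |
| 2.00 | 8.8 | 2.7 |
| 3.00 | 11.9 | 2.8 |
| 4.00 | 13.3 | 2.2 |

(readings scatter by 1 percentage point)

- percent here means Z units held: one D counts as two
- the analysis behind the earlier runs scatters by 1 percentage point, standard deviation
- steps thought possible: 2 Z -> D; Z + E -> J; E + Q -> L; Z + E -> X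

"What sets the share?" Z + E gives J and Z + E gives X, so if each rate goes as [Z][E], at one temperature [Z] and [E] cancel from their ratio. Feeding Z or E moves [Z] and [E], so it can move the yield but not the share.

"What do you carry?" The split, the selectivity factor written as a share: J over J plus X, summed across the noon readings at 25 °C: 80.7%.

"Why sum? The last noon reading gives 86.3%." That reading rests on X of 3.2% with a scatter of 1 percentage point, so one reading is worth little.

"Noon held 0.025 M of Q; the recipes hold 0.0500 M." E + Q gives L and lowers [E], and [E] cancels.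

"And birch, which isn't at one temperature?" Winter and dusk together, at 10 °C, read 84.5%, higher than the split. But J reads 20.2% in noon at 120 s and 10.2% in winter at 2.00 min, a ratio of 1.98 as read, with the temperature and Q both different between those runs. I take that reading as J forming more slowly in the cold; birch's addition at −15 °C is colder than winter, so I expect it to make little J, and I commit to the split for each flask.

The forecast said 83% for maple, 83% for oak, 83% for elm, 83.5% for birch, and all alike: "feed mode changes yield but not share". Its figures stand above mine; its verdict is my verdict.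

The flasks give 81.4% for maple, 81.4% for oak, 81.4% for elm, 81.5% for birch: all alike.

    2 Z → D (k = 0.140 M⁻¹ s⁻¹, Ea = 41.0 kJ mol⁻¹)
    Z + E → J (k = 0.0310 M⁻¹ s⁻¹, Ea = 52.0 kJ mol⁻¹)
    E + Q → L (k = 0.240 M⁻¹ s⁻¹, Ea = 57.0 kJ mol⁻¹)
    Z + E → X (k = 0.00710 M⁻¹ s⁻¹, Ea = 59.0 kJ mol⁻¹)
    (constants at 25 °C)

In elm at 2.00 min, Z goes to D at 2.4 times its rate to J, and D stands at 44.3% against J at 15.1%. The split follows J through that loss: elm's J implies X of 3.61%, and the flask holds 3.46%. In elm's neighbour with 10.0 equiv of E, J reaches 52.5%, the split implies X of 12.6%, and the flask holds 12.0%.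

The earlier runs and the new flask were computed for an exercise; noise was put on by code.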